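The earlier runs and the new flask are calculated with made-up constants, and the scatter is random.

If the product reading of larch at 30.0 h were off by its scatter, that would be 2 percentage points against 36%, so I asked first which of the given numbers had to be known well.

in all of them: gas 200 mM (held)
- larch: starting material 0.29 M; run made earlier
- dawn: starting material 0.20 M; time 30 h
- winter: starting material 0.40 M; time 30 h
- noon: starting material 0.80 M; time 30 h
- spring: starting material 1.5 M; time 30 h
- summer: starting material 3.0 M; time 30 h

larch run (percent of the starting material charged)

| time / h | product / % | starting material / % |
|---|---|---|
| 8.00 | 5 | 1 |
| 15.0 | 16 | 0 |
| 25.0 | 27 | 0 |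
| 30.0 | 36 | 2 |

(standard deviation of a reading: 2 percentage points)

- the earlier runs were read with a standard deviation of 2 percentage points
- at the start none of the gas is in solution
- "hardly changes" means that all values lie within two and a half points (for a concentration: within two and a half percent of the largest)

1. [product] at the end for dawn, winter, noon, spring, summer, in this order
2. how that number moves from the first to the last of them (rises, then falls / falls, then rises / hardly changes / rises all the way / falls all the way)

The gas was held at 200 mM, equal to larch, so an error there would shift the flasks together. In larch the starting material stood at 1% by 8.00 h, earlier than 30 h, so I needed no exact rate for its loss. The charge was the number that mattered, because a fixed share of each charge and a fixed amount give different rows. So I counted turnovers: the product count, the amount of product made by 30 h, read from larch as 0.104 M, is 52.2% of dawn's charge and 3.48% of summer's. Larch product kept climbing, 16%, 27%, 36%, without slowing, so I committed to a fixed count.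

The forecast likewise stood at 0.104 M from dawn to summer, hardly changes: “Its rate is then set by something else, such as the held gas or a catalyst, and not by the charge”.

The flasks gave 0.0941 M, 0.112 M, 0.119 M, 0.122 M and 0.123 M, which rises all the way.

    open intermediate + second intermediate → product (k = 1.30 L mol⁻¹ h⁻¹)
    gas ⇌ partner, rate k2*(csat - [partner]) (kL = 0.120 h⁻¹)
    partner → second intermediate (k = 0.0340 h⁻¹)
    starting material → open intermediate (k = 0.560 h⁻¹)

Against the count, dawn's share of 52.2% stood at 47.1% and summer's of 3.48% at 4.12%. In dawn at 9.09 h, second intermediate had a half-life of 2.8 h by its reaction with open intermediate, shorter than the 20 h of partner by its reaction to second intermediate alone. At 30.0 h, dawn still held 0.0307 M of second intermediate beside 52.9% of open intermediate, against 0.00140 M beside 95.9% in summer.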